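**Plan**
- Retrosynthesis: the C3–OH bond is cut first, then the 7-O–prenyl bond (a benzyl group stands in for prenyl during the palladium chemistry). Ring C is then cut at C4a–C4, C4–C3 and O1–C2.
- Enabling feature: in ring C the carbonyl carbon C4 is a lone one-carbon unit between aryl carbon C4a of ring A and alkene carbon C3, and O1 sits ortho to C4a. Ring C therefore falls apart into an ortho-iodophenol (ring A), carbon monoxide (C4) and an arylacetylene (C3, C2 and ring B).
- Forward: ring A is iodinated, then rings A and B are joined through CO and ring C closes in the same pot. The 7-O-benzyl group is then exchanged for prenyl, and C3 is hydroxylated last by lithiation, borylation and oxidation.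
- Stereochemistry: the target has no stereocentre and no stereogenic alkene (the prenyl alkene carries two methyl groups), so nothing has to be controlled.

Key step: step 2

Remarks: compounds 1, 3, 4 and 9 are taken as commercial. Enaminone 6 is a push–pull alkene whose geometry is mobile and irrelevant to ring closure, so it is drawn without alkene descriptors.

**Step 1**
Reactants: 1 3-(benzyloxy)phenol
Product: 2 5-(benzyloxy)-2-iodophenol
Conditions: I2 (1.0 equiv), NaHCO3, THF/H2O (1:1), 0 °C to rt
Reagents that add atoms: iodine, [I][I]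
Why: Electrophilic aromatic iodination of the bicarbonate-buffered phenol should go to the carbon ortho to the hydroxyl and para to the benzyloxy group, which both oxygens activate and which is less hindered than the carbon between them, and one equivalent of iodine at 0 °C should hold the reaction at the monoiodide.

**Step 2**
Reactants: 2 5-(benzyloxy)-2-iodophenol; 3 carbon monoxide; 4 4-ethynyl-1,2-dimethoxybenzene
Product: 7 7-(benzyloxy)-2-(3,4-dimethoxyphenyl)-4H-chromen-4-one, via ortho-hydroxyaryl ynone 5 (not isolated), via diethylamino enaminone 6 (not isolated)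
Conditions: PdCl2(dppf) (5 mol%; dppf = 1,1'-bis(diphenylphosphino)ferrocene), CO (20 bar), Et2NH (solvent), 120 °C, autoclave
Reagents that add atoms: none
Why: Zerovalent palladium, formed in situ from the divalent precatalyst PdCl2(dppf), should insert into the C–I bond of 2, CO should insert to give the aroylpalladium iodide, and the amine-activated acetylide of 4 should couple with it, forming C4a–C4 and C4–C3 in ynone 5. Diethylamine then adds to the ynone to give enaminone 6, and the ortho phenol attacks the amine-bearing carbon and expels diethylamine, forming O1–C2. The closest known reaction type is the palladium-catalysed carbonylative Sonogashira coupling–cyclisation of ortho-iodophenols with terminal arylacetylenes to flavones. Ring C closes by a 6-endo-trig addition–elimination on the enaminone (in net terms a 6-endo-dig oxa-Michael closure of the ynone), and no stereocentre is created. The step needs flavone rather than aurone (5-exo) closure, which the secondary amine secures because the enaminone offers the phenol only the aryl-bearing carbon, and it needs carbonylative rather than direct coupling, which the CO pressure secures. The benzyl ether is inert here, whereas a prenyl ether would be ionised by zerovalent palladium in an amine.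

**Step 3**
Reactants: 7 7-(benzyloxy)-2-(3,4-dimethoxyphenyl)-4H-chromen-4-one
Product: 8 2-(3,4-dimethoxyphenyl)-7-hydroxy-4H-chromen-4-one
Conditions: H2 (1 atm), 10% Pd/C, EtOAc/MeOH, rt
Reagents that add atoms: none
Why: Heterogeneous hydrogenolysis of a benzyl aryl ether is fast at atmospheric pressure, whereas the C2=C3 bond of the flavone is a doubly aryl-conjugated vinylogous ester that should survive if the reaction is stopped once 7 is consumed.

**Step 4**
Reactants: 8 2-(3,4-dimethoxyphenyl)-7-hydroxy-4H-chromen-4-one; 9 prenyl bromide (1-bromo-3-methylbut-2-ene)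
Product: 10 2-(3,4-dimethoxyphenyl)-7-[(3-methylbut-2-en-1-yl)oxy]-4H-chromen-4-one
Conditions: K2CO3 (1.5 equiv), acetone, reflux
Reagents that add atoms: none
Why: In this Williamson etherification the 7-hydroxyl is a vinylogous acid that carbonate deprotonates fully, and the phenoxide should displace the primary allylic bromide at oxygen in SN2 fashion in a polar aprotic solvent.

**Step 5**
Reactants: 10 2-(3,4-dimethoxyphenyl)-7-[(3-methylbut-2-en-1-yl)oxy]-4H-chromen-4-one
Product: 13 2-(3,4-dimethoxyphenyl)-3-hydroxy-7-[(3-methylbut-2-en-1-yl)oxy]-4H-chromen-4-one, via 3-lithioflavone 11 (not isolated), via lithium trimethoxyborate 12 (not isolated)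
Conditions: LiN(iPr)2 (LDA, 1.2 equiv), THF, −78 °C; B(OMe)3, −78 to 0 °C; then AcOH, 30% H2O2, 0 °C to rt
Reagents that add atoms: hydrogen peroxide, OO
Why: Lithiation–borylation–oxidation of a flavone at C3 is a known way to flavonols: LDA removes the C3 hydrogen beside the carbonyl at −78 °C where the 3-lithio species does not yet ring-open, trimethyl borate traps it as the borate, and hydrogen peroxide in cold acetic acid brings about the 1,2-shift of C3 from boron to oxygen while leaving the unactivated prenyl alkene and the aryl ethers alone.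

**Compound list**
1 | 3-(benzyloxy)phenol | Oc1cccc(OCc2ccccc2)c1 | starting material
2 | 5-(benzyloxy)-2-iodophenol | Oc1cc(OCc2ccccc2)ccc1I | intermediate
3 | carbon monoxide | [C-]#[O+] | starting material
4 | 4-ethynyl-1,2-dimethoxybenzene | C#Cc1ccc(OC)c(OC)c1 | starting material
5 | 1-[4-(benzyloxy)-2-hydroxyphenyl]-3-(3,4-dimethoxyphenyl)prop-2-yn-1-one (formed in situ) | COc1ccc(C#CC(=O)c2ccc(OCc3ccccc3)cc2O)cc1OC | intermediate
6 | 1-[4-(benzyloxy)-2-hydroxyphenyl]-3-(diethylamino)-3-(3,4-dimethoxyphenyl)prop-2-en-1-one (formed in situ; alkene geometry not fixed) | CCN(CC)C(=CC(=O)c1ccc(OCc2ccccc2)cc1O)c1ccc(OC)c(OC)c1 | intermediate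
7 | 7-(benzyloxy)-2-(3,4-dimethoxyphenyl)-4H-chromen-4-one | COc1ccc(-c2cc(=O)c3ccc(OCc4ccccc4)cc3o2)cc1OC | intermediate
8 | 2-(3,4-dimethoxyphenyl)-7-hydroxy-4H-chromen-4-one | COc1ccc(-c2cc(=O)c3ccc(O)cc3o2)cc1OC | intermediate
9 | prenyl bromide (1-bromo-3-methylbut-2-ene) | CC(C)=CCBr | starting material
10 | 2-(3,4-dimethoxyphenyl)-7-[(3-methylbut-2-en-1-yl)oxy]-4H-chromen-4-one | COc1ccc(-c2cc(=O)c3ccc(OCC=C(C)C)cc3o2)cc1OC | intermediate
11 | {2-(3,4-dimethoxyphenyl)-7-[(3-methylbut-2-en-1-yl)oxy]-4-oxo-4H-chromen-3-yl}lithium (formed in situ) | [Li]c1c(-c2ccc(OC)c(OC)c2)oc2cc(OCC=C(C)C)ccc2c1=O | intermediate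
12 | lithium {2-(3,4-dimethoxyphenyl)-7-[(3-methylbut-2-en-1-yl)oxy]-4-oxo-4H-chromen-3-yl}trimethoxyborate (formed in situ) | [Li+].CO[B-](OC)(OC)c1c(-c2ccc(OC)c(OC)c2)oc2cc(OCC=C(C)C)ccc2c1=O | intermediate
13 | 2-(3,4-dimethoxyphenyl)-3-hydroxy-7-[(3-methylbut-2-en-1-yl)oxy]-4H-chromen-4-one (CNP0167607.0) | COc1ccc(-c2oc3cc(OCC=C(C)C)ccc3c(=O)c2O)cc1OC | target

**Step count**
Total steps: 5. Longest linear sequence: 5 steps (1 → 2 → 7 → 8 → 10 → 13).

**Steps most likely to fail**

Step 2. The risks are direct, CO-free coupling followed by closure to a 2-arylbenzofuran, 5-exo closure of the ynone to an aurone, and sluggish oxidative addition into the electron-rich, phenoxide-bearing aryl iodide. The fallback separates carbon–carbon bond formation from ring closure; it sets out from 2 and returns at 7. Compound 2 would be acetylated (Ac2O, pyridine) to 5-(benzyloxy)-2-iodophenyl acetate F1. Copper-free carbonylative Sonogashira coupling of the acetate with 3 and 4 under mild conditions and a tertiary amine (PdCl2(PPh3)2, Et3N, CO 1 atm, THF, rt) should give the isolable ynone 5-(benzyloxy)-2-[3-(3,4-dimethoxyphenyl)prop-2-ynoyl]phenyl acetate F2. Treatment with Et2NH in EtOH should then cleave the acetate and cyclise through 5 and 6 to 7.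

Step 5. The risks are ring opening of the 3-lithio species by β-elimination of the ring phenoxide, competing deprotonation at the allylic ether methylene, and protodeboronation before oxidation. The fallback replaces the anionic hydroxylation by an electrophilic one carried out before the prenyl group is present; it sets out from 7 and returns at 13.
- Dimethyldioxirane in acetone/CH2Cl2 at 0 °C should epoxidise 7 to racemic cis-fused 7-(benzyloxy)-2-(3,4-dimethoxyphenyl)-2,3-epoxy-2,3-dihydro-4H-chromen-4-one F3.
- Catalytic TsOH in CH2Cl2 should open the epoxide to 7-(benzyloxy)-2-(3,4-dimethoxyphenyl)-3-hydroxy-4H-chromen-4-one F4.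
- Hydrogenolysis (H2, 10% Pd/C) should give 2-(3,4-dimethoxyphenyl)-3,7-dihydroxy-4H-chromen-4-one F5.
- One equivalent each of K2CO3 and prenyl bromide 9 in acetone at rt should alkylate the more acidic 7-hydroxyl in preference to the hydrogen-bonded 3-hydroxyl and give 13.

Step 1. The risks are iodination para to the hydroxyl or at the carbon between the two oxygens, and over-iodination. The fallback masks the phenol so that the benzyloxy group alone directs; it sets out from 1 and returns at 2. Pivaloylation of 1 (pivaloyl chloride, Et3N, cat. DMAP, CH2Cl2) would give 3-(benzyloxy)phenyl pivalate F6. Iodination with N-iodosuccinimide and catalytic TFA in MeCN should go para to the only strong donor and give 5-(benzyloxy)-2-iodophenyl pivalate F7. Saponification (KOH, MeOH/H2O, then aqueous HCl) should return 2.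

**Further compounds**
F1 | step 2 | 5-(benzyloxy)-2-iodophenyl acetate | CC(=O)Oc1cc(OCc2ccccc2)ccc1I
F2 | step 2 | 5-(benzyloxy)-2-[3-(3,4-dimethoxyphenyl)prop-2-ynoyl]phenyl acetate | COc1ccc(C#CC(=O)c2ccc(OCc3ccccc3)cc2OC(C)=O)cc1OC
F3 | step 5 | cis-fused 7-(benzyloxy)-2-(3,4-dimethoxyphenyl)-2,3-epoxy-2,3-dihydro-4H-chromen-4-one (racemic, one enantiomer drawn) | COc1ccc([C@@]23Oc4cc(OCc5ccccc5)ccc4C(=O)[C@@H]2O3)cc1OC
F4 | step 5 | 7-(benzyloxy)-2-(3,4-dimethoxyphenyl)-3-hydroxy-4H-chromen-4-one | COc1ccc(-c2oc3cc(OCc4ccccc4)ccc3c(=O)c2O)cc1OC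
F5 | step 5 | 2-(3,4-dimethoxyphenyl)-3,7-dihydroxy-4H-chromen-4-one | COc1ccc(-c2oc3cc(O)ccc3c(=O)c2O)cc1OC
F6 | step 1 | 3-(benzyloxy)phenyl pivalate | CC(C)(C)C(=O)Oc1cccc(OCc2ccccc2)c1
F7 | step 1 | 5-(benzyloxy)-2-iodophenyl pivalate | CC(C)(C)C(=O)Oc1cc(OCc2ccccc2)ccc1I
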